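**Plan**

- Retrosynthesis first cuts the C2'–O methyl bond, then takes ring B apart at C1'–C2', C2'–C3' and C5'–C6'. This is possible because ring B carries oxygen at C2', C4' and C5' with the C2' and C5' oxygens para to each other, the 4-alkoxyphenol pattern that a chromium carbene, an alkyne and CO assemble.
- In that cut C2' is a CO ligand, C5' the carbene carbon, C4' and C3' the methoxyvinyl group, and C1' and C6' the alkyne of a 3-ethynylchromone.
- The ethynylchromone is cut at C3–C(sp) (Sonogashira), the prenyl group at its olefin (cross-metathesis of an allyl group), the C8–allyl bond by Claisen rearrangement, and ring C at O1–C2 (enaminone iodocyclisation), back to commercial paeonol.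
- Forward: ring A is bought, ring C closes in step 4, the prenyl and ethynyl groups follow, and ring B is built in step 9 from alkyne 9 and carbene complex 14 (step 8); a final O-methylation gives the target.
- Stereochemistry: the target has no stereocentre and no stereogenic double bond, so nothing has to be set.

Key step: step 9

Assumption: the acyclic complex 14 is taken to be as stable and as reactive as the known methoxycarbene chromium complexes made from lithiated cyclic enol ethers; it is made fresh and used at once.

**Route**

Step 1
Reactants: 1 paeonol
Product: 2 1-(2-allyloxy-4-methoxyphenyl)ethanone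
Conditions: allyl bromide, K2CO3, DMF, 60 °C
Reagents that add atoms: allyl bromide, C=CCBr
Why: Williamson ether synthesis on the only phenol present; a reactive allylic bromide in a dipolar aprotic solvent should overcome the hydrogen bond of the chelated hydroxyl.

Step 2
Reactants: 2 1-(2-allyloxy-4-methoxyphenyl)ethanone
Product: 3 1-(3-allyl-2-hydroxy-4-methoxyphenyl)ethanone
Conditions: PhNEt2, 200 °C
Reagents that add atoms: none
Why: Aromatic Claisen rearrangement; the only free ortho position of the aryl allyl ether is C3, so the [3,3] shift should place the allyl group between the two oxygens and tautomerisation should restore the chelated phenol.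

Step 3
Reactants: 3 1-(3-allyl-2-hydroxy-4-methoxyphenyl)ethanone
Product: 4 (E)-1-(3-allyl-2-hydroxy-4-methoxyphenyl)-3-(dimethylamino)prop-2-en-1-one
Conditions: Me2NCH(OMe)2, toluene, 100 °C
Reagents that add atoms: N,N-dimethylformamide dimethyl acetal, COC(OC)N(C)C
Why: Enaminone formation by condensation of the methyl ketone with the amide acetal, which should give the thermodynamically preferred E isomer and leave the chelated phenol free.

Step 4
Reactants: 4 (E)-1-(3-allyl-2-hydroxy-4-methoxyphenyl)-3-(dimethylamino)prop-2-en-1-one
Product: 5 8-allyl-3-iodo-7-methoxychromen-4-one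
Conditions: I2 (1.1 equiv), CHCl3, rt; aq. Na2S2O3 work-up
Reagents that add atoms: iodine, II
Why: Iodocyclisation of a 2-hydroxyaryl enaminone (α-iodination, attack of the phenol on the iminium carbon, loss of dimethylamine) should close ring C, the enaminone carbon being far more nucleophilic towards iodine than the monosubstituted allyl olefin.

Step 5
Reactants: 5 8-allyl-3-iodo-7-methoxychromen-4-one
Product: 6 3-iodo-7-methoxy-8-(3-methylbut-2-enyl)chromen-4-one
Conditions: 2-methylbut-2-ene (excess), second-generation Grubbs catalyst RuCl2(=CHPh)(PCy3)(H2IMes) (5 mol %), CH2Cl2, sealed tube, 40 °C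
Reagents that add atoms: 2-methylbut-2-ene, CC=C(C)C
Why: Olefin cross-metathesis of a terminal allyl arene with excess 2-methylbut-2-ene is the standard allyl-to-prenyl conversion, and the trisubstituted, electron-poor iodo-enone olefin of ring C should not engage the ruthenium carbene.

Step 6
Reactants: 6 3-iodo-7-methoxy-8-(3-methylbut-2-enyl)chromen-4-one; 7 trimethylsilylacetylene
Product: 8 7-methoxy-8-(3-methylbut-2-enyl)-3-[(trimethylsilyl)ethynyl]chromen-4-one
Conditions: PdCl2(PPh3)2 (3 mol %), CuI (5 mol %), Et3N, THF, rt
Reagents that add atoms: none
Why: Sonogashira coupling at the activated C3–I bond of a 3-iodochromone; a tertiary amine is chosen because it cannot add to C2 and open ring C.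

Step 7
Reactants: 8 7-methoxy-8-(3-methylbut-2-enyl)-3-[(trimethylsilyl)ethynyl]chromen-4-one
Product: 9 3-ethynyl-7-methoxy-8-(3-methylbut-2-enyl)chromen-4-one
Conditions: Bu4NF, AcOH, THF, 0 °C
Reagents that add atoms: none
Why: Fluoride-induced protodesilylation of the alkynylsilane, buffered with acetic acid so that no basic nucleophile attacks C2 of the chromone.

Step 8
Reactants: 10 methyl vinyl ether; 11 chromium hexacarbonyl Cr(CO)6
Product: 14 pentacarbonyl[methoxy(1-methoxyvinyl)carbene]chromium, via 1-methoxyvinyllithium 12 (not isolated), via lithium acylchromate 13 (not isolated)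
Conditions: t-BuLi, THF, −78 to 0 °C; Cr(CO)6, THF, −78 °C to rt; Me3OBF4, CH2Cl2, 0 °C
Reagents that add atoms: trimethyloxonium tetrafluoroborate, C[O+](C)C.F[B-](F)(F)F
Why: Fischer carbene synthesis: α-lithiation of the enol ether, addition of the vinyllithium to a CO ligand of Cr(CO)6 and O-methylation of the acylchromate with Meerwein salt under anhydrous conditions that spare the enol ether.

Step 9
Reactants: 9 3-ethynyl-7-methoxy-8-(3-methylbut-2-enyl)chromen-4-one; 14 pentacarbonyl[methoxy(1-methoxyvinyl)carbene]chromium
Product: 16 3-(2-hydroxy-4,5-dimethoxyphenyl)-7-methoxy-8-(3-methylbut-2-enyl)chromen-4-one, via tricarbonylchromium arene complex 15 (not isolated)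
Conditions: 14 (1.5 equiv), THF, 50 °C, Ar; then air, daylight, CH2Cl2, rt
Reagents that add atoms: none
Why: Dötz benzannulation: loss of one CO from 14 lets the terminal alkyne of 9 insert into the Cr=C bond, CO insertion gives a chromium-bound dienylketene, and six-electron electrocyclisation followed by enolisation gives ring B as the Cr(CO)3-bound 4-methoxyphenol 15, from which air and light remove the metal. The closest known reactions are the benzannulations of alkenyl(methoxy)carbene chromium complexes, including α-alkoxyalkenyl ones made from lithiated cyclic enol ethers, with terminal aryl- and alkenylacetylenes. Ring B closes by electrocyclic ring closure of the dienylketene between the ketene carbon (C2') and the former vinyl CH2 (C3'), the bonds C5'–C6' and C1'–C2' having been made by the alkyne and CO insertions. No stereocentre is formed. The step needs insertion with the chromone-bearing alkyne carbon next to the CO-derived carbon, which a terminal alkyne secures on steric grounds, and it needs the alkyne to react in preference to the prenyl and chromone olefins, which should hold because trisubstituted olefins are not cyclopropanated at 50 °C. Phenol formation over cyclopentannulation is favoured by the alkenyl carbene, by chromium and by the ethereal solvent.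

Step 10
Reactants: 16 3-(2-hydroxy-4,5-dimethoxyphenyl)-7-methoxy-8-(3-methylbut-2-enyl)chromen-4-one
Product: 17 prebarbigerone
Conditions: MeI, K2CO3, acetone, reflux
Reagents that add atoms: iodomethane, CI
Why: Williamson methylation of the single phenol; the chromone, the aryl methyl ethers and the prenyl olefin are inert to carbonate and iodomethane.

**Compound list**

1 | paeonol, 1-(2-hydroxy-4-methoxyphenyl)ethanone | CC(=O)c1ccc(OC)cc1O | starting material
2 | 1-(2-allyloxy-4-methoxyphenyl)ethanone | CC(=O)c1ccc(OC)cc1OCC=C | intermediate
3 | 1-(3-allyl-2-hydroxy-4-methoxyphenyl)ethanone | CC(=O)c1ccc(OC)c(CC=C)c1O | intermediate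
4 | (E)-1-(3-allyl-2-hydroxy-4-methoxyphenyl)-3-(dimethylamino)prop-2-en-1-one | CN(C)/C=C/C(=O)c1ccc(OC)c(CC=C)c1O | intermediate
5 | 8-allyl-3-iodo-7-methoxychromen-4-one | O=c1c(I)coc2c(CC=C)c(OC)ccc12 | intermediate
6 | 3-iodo-7-methoxy-8-(3-methylbut-2-enyl)chromen-4-one | O=c1c(I)coc2c(CC=C(C)C)c(OC)ccc12 | intermediate
7 | trimethylsilylacetylene | C#C[Si](C)(C)C | starting material
8 | 7-methoxy-8-(3-methylbut-2-enyl)-3-[(trimethylsilyl)ethynyl]chromen-4-one | C[Si](C)(C)C#Cc1coc2c(CC=C(C)C)c(OC)ccc2c1=O | intermediate
9 | 3-ethynyl-7-methoxy-8-(3-methylbut-2-enyl)chromen-4-one | C#Cc1coc2c(CC=C(C)C)c(OC)ccc2c1=O | intermediate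
10 | methyl vinyl ether | C=COC | starting material
11 | chromium hexacarbonyl Cr(CO)6 | O=C=[Cr](=C=O)(=C=O)(=C=O)(=C=O)=C=O | starting material
12 | 1-methoxyvinyllithium (not isolated) | [Li]C(=C)OC | intermediate
13 | lithium pentacarbonyl(2-methoxyacryloyl)chromate Li[(CO)5CrC(O)C(OMe)=CH2] (not isolated) | [Li+].COC(=C)C([O-])=[Cr](=C=O)(=C=O)(=C=O)(=C=O)=C=O | intermediate
14 | pentacarbonyl[methoxy(1-methoxyvinyl)carbene]chromium | COC(=C)C(OC)=[Cr](=C=O)(=C=O)(=C=O)(=C=O)=C=O | intermediate
15 | tricarbonylchromium complex of phenol 16, Cr(CO)3 bound η6 to ring B (not isolated) | COc1cc(O)c(-c2coc3c(CC=C(C)C)c(OC)ccc3c2=O)cc1OC.O=C=[Cr](=C=O)=C=O | intermediate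
16 | 3-(2-hydroxy-4,5-dimethoxyphenyl)-7-methoxy-8-(3-methylbut-2-enyl)chromen-4-one | COc1cc(O)c(-c2coc3c(CC=C(C)C)c(OC)ccc3c2=O)cc1OC | intermediate
17 | prebarbigerone, 7-methoxy-8-(3-methylbut-2-enyl)-3-(2,4,5-trimethoxyphenyl)chromen-4-one | COc1cc(OC)c(-c2coc3c(CC=C(C)C)c(OC)ccc3c2=O)cc1OC | target

**Step count**

Total: 10 steps. Longest linear sequence: 9 steps (steps 1 to 7, 9 and 10); step 8 is a one-step side branch.

**Steps most likely to fail**

1. Step 9. After alkyne insertion the chromone C4 carbonyl may chelate chromium and divert the vinylcarbene, cyclopentannulation or alkyne oligomerisation may compete, and the electron-rich hydroquinone monoether may be over-oxidised during demetalation. Fallback: ring B is attached instead of built. The route sets out from iodochromone 6, which undergoes Suzuki–Miyaura coupling with commercial (2,4,5-trimethoxyphenyl)boronic acid (Pd(PPh3)4, K2CO3, DME/H2O, 80 °C), the established way to isoflavones from 3-iodochromones. It comes back at target 17 and makes no new compound (F0).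

2. Step 8. O-Methylation of the α-alkoxyvinyl acylchromate with the hard oxonium salt may be outrun by hydrolysis of the enol ether or by decomposition of the acylate. Fallback: the route sets out from acylchromate 13, made as in step 8. Cation exchange with Me4NBr in water should give the storable tetramethylammonium acylchromate F1. Acetyl bromide in CH2Cl2 at −40 °C should convert it into the acetoxycarbene complex F2. Methanol, added at −40 °C and warmed to 0 °C, should displace acetate and return the route at carbene complex 14.

3. Step 7. Fluoride or adventitious hydroxide may add to C2 of the alkynyl-activated chromone and open ring C during desilylation. Fallback: the silyl group is avoided. The route sets out from iodochromone 6, which undergoes Stille coupling with tributyl(ethynyl)stannane (Pd(PPh3)4, toluene, 90 °C) under neutral conditions. It comes back at terminal alkyne 9 and makes no new compound (F0).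

**Further compounds**

F0 | step 9 | none | none
F1 | step 8 | tetramethylammonium pentacarbonyl(2-methoxyacryloyl)chromate Me4N[(CO)5CrC(O)C(OMe)=CH2] | C[N+](C)(C)C.COC(=C)C([O-])=[Cr](=C=O)(=C=O)(=C=O)(=C=O)=C=O
F2 | step 8 | pentacarbonyl[acetoxy(1-methoxyvinyl)carbene]chromium | COC(=C)C(OC(C)=O)=[Cr](=C=O)(=C=O)(=C=O)(=C=O)=C=O
F0 | step 7 | none | none
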